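Green was charged with 0.35 equiv of partner and blue with 1.4 equiv, and their last readings of target stand at 21.4 % and 30.7 %.

the same everywhere: solid substrate 0.022 M; free catalyst 0.05 mol%

|  | partner | remark | time |
|---|---|---|---|
| green | 0.35 equiv | run made earlier |  |
| blue | 1.4 equiv | run made earlier |  |
| flask | 0.700 equiv |  | 30 min |

| run | time / min | target / % | starting material / % |
|---|---|---|---|
| green | 2.00 | 11.4 | 23.4 |
| green | 3.00 | 13.9 | 25.9 |
| green | 5.00 | 17.6 | 34.1 |
| green | 8.00 | 19.9 | 38.0 |
| green | 15.0 | 22.1 | 39.2 |
| green | 25.0 | 21.4 | 39.3 |
| blue | 2.00 | 9.8 | 18.6 |
| blue | 3.00 | 10.9 | 22.4 |
| blue | 5.00 | 18.7 | 23.4 |
| blue | 8.00 | 26.7 | 20.5 |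
| blue | 15.0 | 30.6 | 14.4 |
| blue | 25.0 | 30.7 | 16.3 |

(readings scatter by 1 percentage point)

- as a solid, counted per litre of solution: solid substrate
- what was read earlier has a scatter of 1 percentage point, one standard deviation
- candidate steps: catalyst intermediate B -> free catalyst + target; partner + catalyst intermediate A -> catalyst intermediate B; starting material + free catalyst -> catalyst intermediate A; solid substrate <-> starting material; partner + target -> over-reaction product
- at the start none of the solid substrate is in solution
- starting material means what is dissolved; the solid is not counted in it

- Wednesday's: doubling the amount of partner, all else as stated
- Friday's: doubling the solubility of the solid substrate, all else as stated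
- Sunday's: doubling the amount of free catalyst, all else as stated
- Tuesday's: doubling the dissolution coefficient of the solid substrate, all else as stated

1. the target standing at 30 min, as a percentage of the solid substrate charged
2. concentration of starting material in solution at 15 min, in percent of saturation
3. the change that raises the amount of target at 30 min, in percent of the solid substrate charged most ("none" if none brings more than 2 percentage points) (Wednesday's / Friday's / Sunday's / Tuesday's / none)
4. amount of target at 30 min, in percent of the solid substrate charged, after Friday's

**Why does green stop?** Between 15.0 min and 25.0 min its target and its starting material stay flat within the scatter, with starting material at 39.3 %. I read that as a stop for want of partner, the limiting reagent in green, though partner itself was not read.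

**What does partner buy?** One partner joins catalyst intermediate A for each target made, and one more is lost for each target turned into over-reaction product. Once the partner charge is used up, target + 2 × over-reaction product equals the partner charged.

**Can you test that?** In blue, if solid and partner are both used up, over-reaction product is what target and starting material leave of the solid charged. The budget then sums to 137 % against a charge of 1.4 equiv, which is near enough for these readings.

**So what number do you carry?** The ratio of partner taken by the joining step to partner taken by over-reaction, which is (partner charged + target)/(partner charged − target) once the partner charge is used up. Green's last reading gives 4.15 and blue's gives 1.56, so blue's ratio is lower than green's.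

**And this flask?** Its 0.700 equiv is the geometric mean of the two charges, so I take the geometric mean of the two ratios, 2.54, as this flask's partner split, or selectivity factor. Target is then the charge × (split − 1)/(split + 1), which gives 30.5 %.

**Isn't that a guess?** Yes: it is a straight line in logarithms through two runs.

The forecast gave 29.5 %, lower than my figure, with 97 % of saturation, Sunday's as best change, and 31.5 % after Friday's: “Doubling catalyst therefore helps most, since it doubles formation relative to over-reaction.”

The flask gives 28.2 %, 99.9 % of saturation, Sunday's with a gain of 8.6 percentage points, and 31.0 % after Friday's.

    catalyst intermediate B → free catalyst + target (k = 150 s⁻¹)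
    partner + catalyst intermediate A → catalyst intermediate B (k = 770 L mol⁻¹ s⁻¹)
    starting material + free catalyst → catalyst intermediate A (k = 1300 L mol⁻¹ s⁻¹)
    solid substrate ⇌ starting material, rate k4*(cs4 - [starting material]) while solid is left; crystals form when [starting material] > cs4 (solubility = 8.40 mM, k = 0.0130 s⁻¹)
    partner + target → over-reaction product (k = 0.620 L mol⁻¹ s⁻¹)

This flask's split, worked back from its result, is 2.35; at 2.49 min the joining step takes partner 2.1 times as fast as over-reaction, and by 15.0 min partner is down to 0.0140 % of its charge with target at 28.2 %. The neighbour flask with 0.420 equiv of partner ends with 0 % of that partner left and 23.3 % target, and its split is higher than this flask's, at 3.49.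

The runs were generated by integration on assumed constants, noise included.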